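**Remarks on the chemistry**

- Locants follow germacranolide numbering: C1=C2 (Z), C3 ketone, C4(CH3)=C5 (Z), C6 (lactone O), C7, C8 (ester O), C9, C10 (CH3, OH); C11(=C13H2)–C12(=O) is the lactone acrylate; C14 and C15 are the methyls on C10 and C4.
- Assumption: the target is taken as the open (1Z)-hydroxy-enone drawn; the C10 hydroxyl is expected to add reversibly to C3 (ring–chain tautomerism), and the route delivers this tautomeric system with the configurations of the SMILES (6S,7R,8R,10R; 2'R).
- Assumption: ethyl glyoxylate (toluene solution), ethynylmagnesium bromide, hexamethylditin and (R)-2-methylbutanoic acid are purchased.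

## The problem

1. The skeleton is a ten-membered carbocycle (C1–C10) cis-fused at C6/C7 to an α-methylene-γ-butyrolactone (O–C12(=O)–C11(=C13H2)–C7), with methyls on C4 and C10.
2. The ring holds a cross-conjugated dienone, C1=C2–C3(=O)–C4(CH3)=C5, both olefins Z. Ten-membered rings close reluctantly, Z-enones isomerise easily, and the dienone is a Michael and Nazarov substrate, so it should appear last and under neutral conditions.
3. C6 (S), C7 (R) and C8 (R) are contiguous, with O6, C11 and O8 on one face (cis-lactone, acyloxy syn to it). The tertiary carbinol C10 (R) is 1,3-anti to O8. The fifth centre, in the (R)-2-methylbutanoate, is remote and must be bought.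
4. C8 and C10 form a 1,3-pair that can be set on a small fragment. C8 can then direct C7 by 1,2-induction, and C6 is tied to C7 in the bond that makes the lactone. Nothing in the ring can be trusted to set C10 late.
5. Fragile groups: the α-methylene lactone (acceptor; excludes hydrides and organolithiums once present), the allylic lactone C6–O, the C8 oxygen (it can take over the lactone as an 8,12-olide or leave by elimination if activated), and the (Z)-γ-hydroxy-enone C10(OH)–C1=C2–C3=O.
6. Enabling feature: C3 is the only ring carbon that carries nothing but oxygen, and it lies between two (Z)-alkenes whose outer carbons (C1, C5) each bear an oxygenated carbon (C10–OH, C6–O). Each alkenyl terminus (C2, C4) can therefore be made geometrically pure from a propargylic alcohol by hydroxyl-directed trans-hydrometalation, and C3 can be supplied as carbon monoxide between them in the ring-closing event.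

## Retrosynthesis

**25 ⇒ 23 + 24.** The C8–O acyl bond is cut last. An ester at C8 would be a leaving group δ to the metal in the allylindium of step 11 (vinylogous β-elimination to a diene) and would acidify the α-hydrogen of aldehyde 10. C8–O therefore travels as a silyl ether. The forward step must acylate the secondary C8–OH of diol 23 with acid 24 without touching the tertiary or hemiketal hydroxyl.

**23 ⇒ 22.** Two triethylsilyl ethers are removed. The one on O10 is required, not cosmetic: a free C10–OH would trap the acylpalladium of the key step as a butenolide. The forward step needs a desilylation that spares lactone and dienone.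

**22 ⇒ 20 + 21 (key).** Both bonds to C3 (C2–C3 and C3–C4) are cut and C3 becomes carbon monoxide 21. Against cutting C6–C7, C1=C2 or C3–C4 alone (see below), this removes the ring and the sensitive dienone in one operation. It leaves a monocyclic lactone 20 whose two olefin geometries are already fixed. The forward reaction must insert CO before C–C coupling, keep both Z geometries, and transmetalate intramolecularly. The iodide is placed on C2 and tin on C4 so that the alkenylpalladium is far from the C11=C13 acceptor.

**20 ⇒ 13 + 18 (through 19).** C6–C7 and the lactone C12–O bond are cut (Barbier-type 2-(alkoxycarbonyl)allylation). The neighbouring cut C7–C8 would need an α-oxy-β,γ-unsaturated aldehyde to build the bromide, which is configurationally fragile. Here the aldehyde 18 is achiral and four carbons long. The forward step must give the syn adduct (cis-lactone) and choose the C7 face from C8.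

**13 ⇒ 12 ⇒ 10 + 11.** The C13–Br bond, then C7–C11 (Morita–Baylis–Hillman with methyl acrylate 11). This turns the acrylate unit into a commodity and leaves an α-silyloxy aldehyde 10 that carries C8 and C10.

**10 ⇒ 9 ⇒ 8 ⇒ 6.** Oxidation level and protection only, plus the C2–I bond: aldehyde 10 from the primary silyl ether of 9, 9 from triol 8, and 8 from lactone 6 by one hydride operation that both reduces the lactone and converts the alkyne into the (Z)-alkenyl iodide.

**6 ⇒ 3 + 4 (through 5); 3 ⇒ 1 + 2.** C10–C1 is cut (alkynyl addition to a methyl ketone under 1,3-chelation control), then C8–C9 (catalytic asymmetric aldol of acetone 1 with ethyl glyoxylate 2). The C8/C10 pair is thus made from three commodity chemicals, with C8 set by catalyst and C10 by C8.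

**18 ⇒ 17 ⇒ 16 ⇒ 14.** Aldehyde from alcohol, C4–Sn from C4–I, and the (Z)-iodide from but-2-yn-1-ol 14 by the same directed trans-hydroalumination.

## Roads not taken

**Alternative 1:** the obvious route. Cut C6–C7 and the lactone C–O last, and close the ring by intramolecular indium- or chromium-mediated 2-(alkoxycarbonyl)allylation of the seco bromo aldehyde A1, which already contains the dienone. This is how most germacranolides would be drawn. It asks a ten-membered closure to set C6 and C7 under macrocyclic control, for which no model exists. A1 carries a (Z)-4-oxo-enal beside the dienone, both prone to isomerise, and its C8 ester sits δ to the metal. In the chosen plan the same C6–C7 bond is made intermolecularly through an ordinary chair transition state, and the dienone does not exist until the ring closes.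

**Alternative 2:** cut C1=C2; ring-closing metathesis of the vinyl ketone / vinyl carbinol A2. Both olefins are poor metathesis partners (an enone and a hindered tertiary allylic alcohol). The Z geometry would rest on ring strain alone. The C11=C13 methylene offers a competing seven-membered closure with the C1 vinyl group. C3 would still have to be introduced by a separate acylation. The chosen plan fixes both geometries before closure and uses the C3 carbon itself as the closing element.

**Alternative 3:** cut C3–C4 only, with C3 stored as a butenolide carbonyl that also stores C10 and the Z-C1=C2 olefin. Iodine–lithium exchange on A3 and intramolecular addition to the butenolide would give the C3/C10 hemiketal directly. The C4 alkenyl-metal is, however, five atoms from the lactone carbonyl C12 and six from C13, so 5-exo acyl attack and 6-exo conjugate addition would beat a ten-membered closure. Avoiding this means building the methylene lactone after the ring, at a cost of several steps. Palladium/CO is neutral and tolerates lactone and acrylate.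

Key step: step 12

## Route

Step 1
Reactants: 1 acetone; 2 ethyl glyoxylate
Product: 3 ethyl (2R)-2-hydroxy-4-oxopentanoate
Conditions: L-proline (20 mol%), acetone (solvent), rt
Reagents that add atoms: none
Why: Proline-catalysed direct aldol reaction; the acetone enamine adds to the non-enolisable glyoxylate through the hydrogen-bonded enamine–carboxylic acid transition state, and L-proline should expose the face that gives the (R)-carbinol (future C8).

Step 2
Reactants: 3 ethyl (2R)-2-hydroxy-4-oxopentanoate; 4 ethynylmagnesium bromide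
Product: 6 (3R,5R)-5-ethynyl-3-hydroxy-5-methyloxolan-2-one, via open-chain dihydroxy ester 5 (not isolated)
Conditions: HC≡CMgBr (3 equiv), CeCl3 (3 equiv), THF, −78 → −40 °C; aq. NH4Cl; then PPTS (cat.), CH2Cl2, rt
Reagents that add atoms: none
Why: Organocerium alkynylation of a β-alkoxido ketone (low basicity avoids enolisation and retro-aldol); the nucleophile should add axially to the six-membered metal chelate, anti to the C8 substituent, giving the 1,3-anti (8R,10R) pair, and the tertiary alkoxide then closes the γ-lactone, whose diastereomers are separable.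

Step 3
Reactants: 6 (3R,5R)-5-ethynyl-3-hydroxy-5-methyloxolan-2-one
Product: 8 (2R,4R,5Z)-6-iodo-4-methylhex-5-ene-1,2,4-triol, via cyclic alkenylaluminate 7 (not isolated)
Conditions: Red-Al (5 equiv), THF, 0 °C → rt; then I2, THF, −78 → 0 °C; aq. Rochelle salt, Na2S2O3
Reagents that add atoms: iodine, II
Why: Hydroxyl-directed trans-hydroalumination of a propargylic alcohol followed by iodinolysis with retention; aluminium ends on C2 cis to the C10 oxygen in a five-membered aluminate, so the alkenyl iodide is Z, and the lactone is reduced to the 1,2-diol in the same operation.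

Step 4
Reactants: 8 (2R,4R,5Z)-6-iodo-4-methylhex-5-ene-1,2,4-triol
Product: 9 (2R,4R,5Z)-6-iodo-4-methyl-1,2,4-tris[(triethylsilyl)oxy]hex-5-ene
Conditions: TESOTf (3.6 equiv), 2,6-lutidine, CH2Cl2, −78 → 0 °C
Reagents that add atoms: triethylsilyl trifluoromethanesulfonate, CC[Si](CC)(CC)OS(=O)(=O)C(F)(F)F
Why: Exhaustive silylation with a silyl triflate (needed for the tertiary alcohol); the C8 silyl ether is a non-chelating, non-leaving group for step 11 and the C10 silyl ether blocks carbonylative lactonisation in step 12.

Step 5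
Reactants: 9 (2R,4R,5Z)-6-iodo-4-methyl-1,2,4-tris[(triethylsilyl)oxy]hex-5-ene
Product: 10 (2R,4R,5Z)-6-iodo-4-methyl-2,4-bis[(triethylsilyl)oxy]hex-5-enal
Conditions: (COCl)2, DMSO, CH2Cl2, −78 °C; then Et3N, −78 → −30 °C
Reagents that add atoms: none
Why: Swern oxidation of a primary triethylsilyl ether; the chlorosulfonium ion attacks only the unhindered primary silyl ether oxygen and expels Et3SiCl, so the aldehyde forms directly while the secondary and tertiary silyl ethers stay, and the low temperature protects the α-silyloxy centre.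

Step 6
Reactants: 10 (2R,4R,5Z)-6-iodo-4-methyl-2,4-bis[(triethylsilyl)oxy]hex-5-enal; 11 methyl acrylate
Product: 12 methyl (4R,6R,7Z)-3-hydroxy-8-iodo-6-methyl-2-methylidene-4,6-bis[(triethylsilyl)oxy]oct-7-enoate (both C3 epimers)
Conditions: DABCO (1 equiv), methyl acrylate (excess), MeOH (3 equiv), rt
Reagents that add atoms: none
Why: Morita–Baylis–Hillman reaction; α-oxygenated aldehydes are activated acceptors, the alkenyl iodide and silyl ethers are inert to the amine, and the new carbinol configuration at C7 is irrelevant because it is erased in step 7.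

Step 7
Reactants: 12 methyl (4R,6R,7Z)-3-hydroxy-8-iodo-6-methyl-2-methylidene-4,6-bis[(triethylsilyl)oxy]oct-7-enoate
Product: 13 methyl (2Z,4R,6R,7Z)-2-(bromomethyl)-8-iodo-6-methyl-4,6-bis[(triethylsilyl)oxy]octa-2,7-dienoate
Conditions: NBS, Me2S, CH2Cl2, 0 °C → rt
Reagents that add atoms: N-bromosuccinimide, O=C1CCC(=O)N1Br
Why: Bromination with allylic transposition (SN2' displacement of the alkoxysulfonium by bromide), which should give the thermodynamically preferred (Z)-2-(bromomethyl)enoate under near-neutral conditions that spare silyl ethers and the alkenyl iodide.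

Step 8
Reactants: 14 but-2-yn-1-ol
Product: 16 (2Z)-3-iodobut-2-en-1-ol, via cyclic alkenylaluminate 15 (not isolated)
Conditions: Red-Al, THF, 0 °C → rt; then I2, THF, −78 °C
Reagents that add atoms: iodine, II
Why: Same directed trans-hydroalumination/iodinolysis as in step 3; aluminium is delivered to the distal alkyne carbon cis to the CH2O group, so iodine ends on C4 cis to the future C6.

Step 9
Reactants: 16 (2Z)-3-iodobut-2-en-1-ol
Product: 17 (2Z)-3-(trimethylstannyl)but-2-en-1-ol
Conditions: (Me3Sn)2, Pd(PPh3)4 (5 mol%), i-Pr2NEt, THF, 60 °C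
Reagents that add atoms: hexamethylditin, C[Sn](C)(C)[Sn](C)(C)C
Why: Palladium-catalysed stannylation of an alkenyl iodide with a distannane (Stille-type, retention of olefin geometry).

Step 10
Reactants: 17 (2Z)-3-(trimethylstannyl)but-2-en-1-ol
Product: 18 (2Z)-3-(trimethylstannyl)but-2-enal
Conditions: MnO2, CH2Cl2, rt, dark
Reagents that add atoms: none
Why: Neutral allylic oxidation with manganese dioxide; a β-stannyl enal resists protodestannylation because ipso-protonation would place positive charge next to the carbonyl.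

Step 11
Reactants: 13 methyl (2Z,4R,6R,7Z)-2-(bromomethyl)-8-iodo-6-methyl-4,6-bis[(triethylsilyl)oxy]octa-2,7-dienoate; 18 (2Z)-3-(trimethylstannyl)but-2-enal
Product: 20 (4S,5R)-4-[(1R,3R,4Z)-5-iodo-3-methyl-1,3-bis[(triethylsilyl)oxy]pent-4-en-1-yl]-3-methylidene-5-[(1Z)-2-(trimethylstannyl)prop-1-en-1-yl]oxolan-2-one, via seco hydroxy ester 19 (not isolated)
Conditions: In powder, THF/H2O (1:1), rt; then PPTS (cat.), toluene, 40 °C
Reagents that add atoms: none
Why: Barbier-type 2-(alkoxycarbonyl)allylation; the allylindium with C8 cis to CH2In reacts through a chair six-membered transition state (γ-substituent axial) to give the syn adduct, i.e. the cis-lactone (C6, C7). The C7 face is chosen by C8 in a Felkin-type arrangement (H8 eclipsing the olefin, attack anti to C9, silyloxy outside), which places C11 and O8 anti along the chain as the target requires; mild acid then closes the lactone.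

Step 12
Reactants: 20 (4S,5R)-4-[(1R,3R,4Z)-5-iodo-3-methyl-1,3-bis[(triethylsilyl)oxy]pent-4-en-1-yl]-3-methylidene-5-[(1Z)-2-(trimethylstannyl)prop-1-en-1-yl]oxolan-2-one; 21 carbon monoxide
Product: 22 (3aS,4R,6R,7Z,10Z,11aS)-6,10-dimethyl-3-methylidene-4,6-bis[(triethylsilyl)oxy]-3a,4,5,11a-tetrahydrocyclodeca[b]furan-2,9(3H,6H)-dione
Conditions: CO (3 atm), Pd2(dba)3 (10 mol%), AsPh3 (40 mol%), CuI (20 mol%), NMP, 55 °C, syringe-pump addition of 20 over 12 h (final concentration 1 mM)
Reagents that add atoms: none
Why: Oxidative addition of Pd(0) into the C2–I bond, CO insertion to the (Z)-enoyl palladium (C3), intramolecular transmetalation from the C4 stannane and reductive elimination form C2–C3 and C3–C4 and so create the ketone and the ring together. The closest known reaction type is the carbonylative Stille macrocyclisation of an alkenyl halide with an alkenylstannane to a macrocyclic cross-conjugated dienone. The ten-membered ring closes by reductive elimination from an eleven-membered acyl(alkenyl)palladacycle; no stereocentre is created, and both olefin geometries enter with retention from the alkenyl iodide and the alkenylstannane. Carbonylative rather than direct coupling is needed and is secured by CO pressure and by the strain of the nine-membered diene that direct coupling would give. Ring closure rather than oligomerisation is secured by slow addition and by the two Z olefins and the cis-lactone, which turn the chain ends toward each other. The iodide sits on C2 so that the alkenylpalladium is eight atoms from the C11=C13 acceptor (no Heck cyclisation), and the C10 silyl ether prevents capture of the acylpalladium as a butenolide. Triphenylarsine, a weak donor, speeds transmetalation of the hindered stannane and disfavours ionisation of the allylic lactone C6–O bond.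

Step 13
Reactants: 22 (3aS,4R,6R,7Z,10Z,11aS)-6,10-dimethyl-3-methylidene-4,6-bis[(triethylsilyl)oxy]-3a,4,5,11a-tetrahydrocyclodeca[b]furan-2,9(3H,6H)-dione
Product: 23 (3aR,4R,6R,7Z,10Z,11aS)-4,6-dihydroxy-6,10-dimethyl-3-methylidene-3a,4,5,11a-tetrahydrocyclodeca[b]furan-2,9(3H,6H)-dione
Conditions: HF·pyridine, pyridine, THF, 0 °C → rt
Reagents that add atoms: none
Why: Buffered fluoride desilylation of both silyl ethers without base, so lactone and dienone survive; the freed C10 hydroxyl can add reversibly to C3, which should protect the (Z)-enone from isomerisation.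

Step 14
Reactants: 23 (3aR,4R,6R,7Z,10Z,11aS)-4,6-dihydroxy-6,10-dimethyl-3-methylidene-3a,4,5,11a-tetrahydrocyclodeca[b]furan-2,9(3H,6H)-dione; 24 (2R)-2-methylbutanoic acid
Product: 25 [(3aR,4R,6R,7Z,10Z,11aS)-6-hydroxy-6,10-dimethyl-3-methylidene-2,9-dioxo-2,3,3a,4,5,6,9,11a-octahydrocyclodeca[b]furan-4-yl] (2R)-2-methylbutanoate
Conditions: DCC, DMAP (cat.), CH2Cl2, 0 °C
Reagents that add atoms: none
Why: Steglich esterification; only the secondary C8 hydroxyl should be acylated (the C10 and hemiketal hydroxyls are tertiary), and low temperature with catalytic DMAP limits α-epimerisation of the acid and translactonisation.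

## Compound list

1 | acetone | CC(C)=O | starting material
2 | ethyl glyoxylate | CCOC(=O)C=O | starting material
3 | ethyl (2R)-2-hydroxy-4-oxopentanoate | CC(=O)C[C@@H](O)C(=O)OCC | intermediate
4 | ethynylmagnesium bromide | C#C[Mg]Br | starting material
5 | ethyl (2R,4R)-2,4-dihydroxy-4-methylhex-5-ynoate | C#C[C@](C)(O)C[C@@H](O)C(=O)OCC | intermediate (not isolated)
6 | (3R,5R)-5-ethynyl-3-hydroxy-5-methyloxolan-2-one | C#C[C@@]1(C)C[C@@H](O)C(=O)O1 | intermediate
7 | trisodium cyclic (Z)-alkenylaluminate derived from 6 (idealised 1,2-oxaluminole ate complex) | COCCO[Al-]1(OCCOC)O[C@](C)(C[C@@H]([O-])C[O-])C=C1.[Na+].[Na+].[Na+] | intermediate (not isolated)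
8 | (2R,4R,5Z)-6-iodo-4-methylhex-5-ene-1,2,4-triol | I/C=C\[C@](C)(O)C[C@@H](O)CO | intermediate
9 | (2R,4R,5Z)-6-iodo-4-methyl-1,2,4-tris[(triethylsilyl)oxy]hex-5-ene | I/C=C\[C@](C)(O[Si](CC)(CC)CC)C[C@@H](O[Si](CC)(CC)CC)CO[Si](CC)(CC)CC | intermediate
10 | (2R,4R,5Z)-6-iodo-4-methyl-2,4-bis[(triethylsilyl)oxy]hex-5-enal | I/C=C\[C@](C)(O[Si](CC)(CC)CC)C[C@@H](O[Si](CC)(CC)CC)C=O | intermediate
11 | methyl acrylate | C=CC(=O)OC | starting material
12 | methyl (4R,6R,7Z)-3-hydroxy-8-iodo-6-methyl-2-methylidene-4,6-bis[(triethylsilyl)oxy]oct-7-enoate (both C3 epimers) | I/C=C\[C@](C)(O[Si](CC)(CC)CC)C[C@@H](O[Si](CC)(CC)CC)C(O)C(=C)C(=O)OC | intermediate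
13 | methyl (2Z,4R,6R,7Z)-2-(bromomethyl)-8-iodo-6-methyl-4,6-bis[(triethylsilyl)oxy]octa-2,7-dienoate | I/C=C\[C@](C)(O[Si](CC)(CC)CC)C[C@@H](O[Si](CC)(CC)CC)/C=C(\CBr)C(=O)OC | intermediate
14 | but-2-yn-1-ol | CC#CCO | starting material
15 | sodium cyclic alkenylaluminate derived from 14 (idealised) | COCCO[Al-]1(OCCOC)OCC=C1C.[Na+] | intermediate (not isolated)
16 | (2Z)-3-iodobut-2-en-1-ol | OC/C=C(/C)I | intermediate
17 | (2Z)-3-(trimethylstannyl)but-2-en-1-ol | OC/C=C(/C)[Sn](C)(C)C | intermediate
18 | (2Z)-3-(trimethylstannyl)but-2-enal | O=C/C=C(/C)[Sn](C)(C)C | intermediate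
19 | methyl 2-[(2Z,4R,5S,6R,8R,9Z)-4-hydroxy-10-iodo-8-methyl-6,8-bis[(triethylsilyl)oxy]-2-(trimethylstannyl)deca-2,9-dien-5-yl]prop-2-enoate | C=C(C(=O)OC)[C@@H]([C@@H](O)/C=C(/C)[Sn](C)(C)C)[C@H](O[Si](CC)(CC)CC)C[C@@](C)(O[Si](CC)(CC)CC)/C=C\I | intermediate (not isolated)
20 | (4S,5R)-4-[(1R,3R,4Z)-5-iodo-3-methyl-1,3-bis[(triethylsilyl)oxy]pent-4-en-1-yl]-3-methylidene-5-[(1Z)-2-(trimethylstannyl)prop-1-en-1-yl]oxolan-2-one | C=C1C(=O)O[C@@H](/C=C(/C)[Sn](C)(C)C)[C@H]1[C@H](O[Si](CC)(CC)CC)C[C@@](C)(O[Si](CC)(CC)CC)/C=C\I | intermediate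
21 | carbon monoxide | [C-]#[O+] | starting material
22 | (3aS,4R,6R,7Z,10Z,11aS)-6,10-dimethyl-3-methylidene-4,6-bis[(triethylsilyl)oxy]-3a,4,5,11a-tetrahydrocyclodeca[b]furan-2,9(3H,6H)-dione | C=C1C(=O)O[C@H]2/C=C(/C)C(=O)/C=C\[C@](C)(O[Si](CC)(CC)CC)C[C@@H](O[Si](CC)(CC)CC)[C@@H]12 | intermediate
23 | (3aR,4R,6R,7Z,10Z,11aS)-4,6-dihydroxy-6,10-dimethyl-3-methylidene-3a,4,5,11a-tetrahydrocyclodeca[b]furan-2,9(3H,6H)-dione | C=C1C(=O)O[C@H]2/C=C(/C)C(=O)/C=C\[C@](C)(O)C[C@@H](O)[C@@H]12 | intermediate
24 | (2R)-2-methylbutanoic acid | CC[C@@H](C)C(=O)O | starting material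
25 | [(3aR,4R,6R,7Z,10Z,11aS)-6-hydroxy-6,10-dimethyl-3-methylidene-2,9-dioxo-2,3,3a,4,5,6,9,11a-octahydrocyclodeca[b]furan-4-yl] (2R)-2-methylbutanoate | C=C1C(=O)O[C@H]2/C=C(/C)C(=O)/C=C\[C@](C)(O)C[C@@H](OC(=O)[C@H](C)CC)[C@@H]12 | target

## Step count and least certain steps

Total: 14 steps. Longest linear sequence: 11 steps (steps 1–7 and 11–14); steps 8–10 make the second fragment.

**Step 12 (key).** The likely failure is that transmetalation of the hindered 1-methylalkenylstannane inside an eleven-membered palladacycle is too slow. Oligomerisation, protodestannylation or Z→E isomerisation of the enoyl palladium would then compete, and Pd(0) could ionise the allylic lactone C6–O bond. Fallback, setting out from 12 and 18 and returning at 22: the bonds are made in the reverse order. An intermolecular carbonylative Stille coupling of 12 with 18 (Pd, CO) gives methyl (4R,6R,7Z,10Z)-3-hydroxy-6,10-dimethyl-2-methylidene-9,12-dioxo-4,6-bis[(triethylsilyl)oxy]dodeca-7,10-dienoate F1. NBS/Me2S converts it into methyl (2Z,4R,6R,7Z,10Z)-2-(bromomethyl)-6,10-dimethyl-9,12-dioxo-4,6-bis[(triethylsilyl)oxy]dodeca-2,7,10-trienoate F2. The ring is then closed at C6–C7 by intramolecular indium-mediated allylation at high dilution followed by lactonisation, which gives 22.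

**Step 2.** The five-membered chelate through the ester carbonyl may compete with the six-membered ketone chelate, so that 1,3-induction is eroded or reversed. Fallback, setting out from 1 and 2 and returning at 6: use the opposite inherent selectivity and correct the invertible centre. D-Proline gives ethyl (2S)-2-hydroxy-4-oxopentanoate F3. The alkynyl addition, now used in its syn sense, gives (3S,5R)-5-ethynyl-3-hydroxy-5-methyloxolan-2-one F4 with the correct C10. Mitsunobu inversion at C8 with 4-nitrobenzoic acid gives (3R,5R)-5-ethynyl-5-methyl-2-oxooxolan-3-yl 4-nitrobenzoate F5, and mild methanolysis of the aryl ester gives 6.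

**Step 11.** The open allylindium may give poor facial selectivity at C7 relative to C8 (Felkin-type against chelated or anti-to-oxygen attack), or leak to the trans-lactone. Fallback, setting out from 12 and returning at 20: change to a closed-transition-state allylboration. Acetylation of 12 gives methyl (4R,6R,7Z)-3-acetoxy-8-iodo-6-methyl-2-methylidene-4,6-bis[(triethylsilyl)oxy]oct-7-enoate F6. Copper-catalysed SN2' borylation with bis(pinacolato)diboron gives methyl (2E,4R,6R,7Z)-8-iodo-6-methyl-2-[(4,4,5,5-tetramethyl-1,3,2-dioxaborolan-2-yl)methyl]-4,6-bis[(triethylsilyl)oxy]octa-2,7-dienoate F7. Its Lewis-acid-catalysed addition to 18 passes olefin geometry into the cis-lactone through a chair transition state and, after lactonisation, gives 20. A chiral diol on boron could add reagent control if needed.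

**Step 14.** With C8–OH free next to the cis-lactone, acyl transfer to the 8,12-olide may occur, the hemiketal hydroxyl may be acylated as well, or the acid may epimerise under activation. Fallback, setting out from 20 and returning at 25: put the ester on before the ring is closed. Selective cleavage of the secondary silyl ether of 20 (PPTS, MeOH, 0 °C) gives (4R,5R)-4-[(1R,3R,4Z)-1-hydroxy-5-iodo-3-methyl-3-[(triethylsilyl)oxy]pent-4-en-1-yl]-3-methylidene-5-[(1Z)-2-(trimethylstannyl)prop-1-en-1-yl]oxolan-2-one F8. Esterification with 24 gives (1R,3R,4Z)-5-iodo-3-methyl-1-{(2R,3R)-4-methylidene-5-oxo-2-[(1Z)-2-(trimethylstannyl)prop-1-en-1-yl]oxolan-3-yl}-3-[(triethylsilyl)oxy]pent-4-en-1-yl (2R)-2-methylbutanoate F9. The carbonylative macrocyclisation of step 12 then gives [(3aR,4R,6R,7Z,10Z,11aS)-6,10-dimethyl-3-methylidene-2,9-dioxo-6-[(triethylsilyl)oxy]-2,3,3a,4,5,6,9,11a-octahydrocyclodeca[b]furan-4-yl] (2R)-2-methylbutanoate F10, and HF·pyridine gives 25 as the last step.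

## Further compounds

F1 | step 12 | methyl (4R,6R,7Z,10Z)-3-hydroxy-6,10-dimethyl-2-methylidene-9,12-dioxo-4,6-bis[(triethylsilyl)oxy]dodeca-7,10-dienoate | O=C/C=C(/C)C(=O)/C=C\[C@](C)(O[Si](CC)(CC)CC)C[C@@H](O[Si](CC)(CC)CC)C(O)C(=C)C(=O)OC
F2 | step 12 | methyl (2Z,4R,6R,7Z,10Z)-2-(bromomethyl)-6,10-dimethyl-9,12-dioxo-4,6-bis[(triethylsilyl)oxy]dodeca-2,7,10-trienoate | O=C/C=C(/C)C(=O)/C=C\[C@](C)(O[Si](CC)(CC)CC)C[C@@H](O[Si](CC)(CC)CC)/C=C(\CBr)C(=O)OC
F3 | step 2 | ethyl (2S)-2-hydroxy-4-oxopentanoate | CC(=O)C[C@H](O)C(=O)OCC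
F4 | step 2 | (3S,5R)-5-ethynyl-3-hydroxy-5-methyloxolan-2-one | C#C[C@@]1(C)C[C@H](O)C(=O)O1
F5 | step 2 | (3R,5R)-5-ethynyl-5-methyl-2-oxooxolan-3-yl 4-nitrobenzoate | C#C[C@@]1(C)C[C@@H](OC(=O)c2ccc(cc2)[N+](=O)[O-])C(=O)O1
F6 | step 11 | methyl (4R,6R,7Z)-3-acetoxy-8-iodo-6-methyl-2-methylidene-4,6-bis[(triethylsilyl)oxy]oct-7-enoate | I/C=C\[C@](C)(O[Si](CC)(CC)CC)C[C@@H](O[Si](CC)(CC)CC)C(OC(C)=O)C(=C)C(=O)OC
F7 | step 11 | methyl (2E,4R,6R,7Z)-8-iodo-6-methyl-2-[(4,4,5,5-tetramethyl-1,3,2-dioxaborolan-2-yl)methyl]-4,6-bis[(triethylsilyl)oxy]octa-2,7-dienoate | I/C=C\[C@](C)(O[Si](CC)(CC)CC)C[C@@H](O[Si](CC)(CC)CC)/C=C(\CB1OC(C)(C)C(C)(C)O1)C(=O)OC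
F8 | step 14 | (4R,5R)-4-[(1R,3R,4Z)-1-hydroxy-5-iodo-3-methyl-3-[(triethylsilyl)oxy]pent-4-en-1-yl]-3-methylidene-5-[(1Z)-2-(trimethylstannyl)prop-1-en-1-yl]oxolan-2-one | C=C1C(=O)O[C@@H](/C=C(/C)[Sn](C)(C)C)[C@H]1[C@H](O)C[C@@](C)(O[Si](CC)(CC)CC)/C=C\I
F9 | step 14 | (1R,3R,4Z)-5-iodo-3-methyl-1-{(2R,3R)-4-methylidene-5-oxo-2-[(1Z)-2-(trimethylstannyl)prop-1-en-1-yl]oxolan-3-yl}-3-[(triethylsilyl)oxy]pent-4-en-1-yl (2R)-2-methylbutanoate | C=C1C(=O)O[C@@H](/C=C(/C)[Sn](C)(C)C)[C@H]1[C@H](OC(=O)[C@H](C)CC)C[C@@](C)(O[Si](CC)(CC)CC)/C=C\I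
F10 | step 14 | [(3aR,4R,6R,7Z,10Z,11aS)-6,10-dimethyl-3-methylidene-2,9-dioxo-6-[(triethylsilyl)oxy]-2,3,3a,4,5,6,9,11a-octahydrocyclodeca[b]furan-4-yl] (2R)-2-methylbutanoate | C=C1C(=O)O[C@H]2/C=C(/C)C(=O)/C=C\[C@](C)(O[Si](CC)(CC)CC)C[C@@H](OC(=O)[C@H](C)CC)[C@@H]12
A1 | alternative 1 | methyl (2Z,4R,6R,7Z,10Z)-2-(bromomethyl)-6-hydroxy-6,10-dimethyl-4-{[(2R)-2-methylbutanoyl]oxy}-9,12-dioxododeca-2,7,10-trienoate | O=C/C=C(/C)C(=O)/C=C\[C@](C)(O)C[C@@H](OC(=O)[C@H](C)CC)/C=C(\CBr)C(=O)OC
A2 | alternative 2 | (1R,3R)-3-hydroxy-3-methyl-1-{(2S,3R)-4-methylidene-2-[(1Z)-2-methyl-3-oxopenta-1,4-dien-1-yl]-5-oxooxolan-3-yl}pent-4-en-1-yl (2R)-2-methylbutanoate | C=C1C(=O)O[C@@H](/C=C(/C)C(=O)C=C)[C@H]1[C@H](OC(=O)[C@H](C)CC)C[C@@](C)(O)C=C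
A3 | alternative 3 | (5R)-5-{(2R)-2-[(2R,3S)-2-[(1Z)-2-iodoprop-1-en-1-yl]-4-methylidene-5-oxooxolan-3-yl]-2-[(triethylsilyl)oxy]ethyl}-5-methylfuran-2(5H)-one | C=C1C(=O)O[C@@H](/C=C(/C)I)[C@H]1[C@H](O[Si](CC)(CC)CC)C[C@]1(C)C=CC(=O)O1
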